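## Retrosynthetic overview

1. The target's C14(R)/C15(S) pair corresponds to anti C/O addition across a (Z)-C14=C15 olefin. Both centres therefore come from one peptide-catalysed, OH-directed epoxidation of (2Z,6E)-farnesol (1) to the cis-epoxy alcohol 2, activated as triflate 3 (carries C13–C23).
2. Ring carbons C1–C12 come from (2E,6E)-farnesyl bromide (4) via sulfone 5, 12-ol 6 and sulfone/sulfide 7 (C1 = CH2SO2Ph, C12 = CH2SPh).
3. Disconnections C12–C13 and C1–C14 are made in one pot: dianion of 7 + 3 gives macrocycle 8. This is the only ring (14-membered), and C14 is set by SN2 inversion.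
4. Reductive removal of both sulfur groups from 8 gives colleterpenol (9).

Assumption and convention: (2Z,6E)-farnesol (CAS 3790-71-4) is bought as the single geometric isomer; locants C1–C23 follow hexaprenyl numbering (ring = C1–C14, ring CH = C14, carbinol = C15).

## Route

**Step 1**
Reactants: 1, (2Z,6E)-farnesol
Product: 2, [(2R,3S)-3-[(3E)-4,8-dimethylnona-3,7-dien-1-yl]-3-methyloxiran-2-yl]methanol (cis-2,3-epoxide)
Conditions: Boc-Asp-containing tetrapeptide catalyst (10 mol %, enantiomer delivering 2R,3S), HOBt·H2O (10 mol %), DMAP (10 mol %), DIC (2 equiv), 30 % aq H2O2 (2.5 equiv), CH2Cl2, 4 °C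
Reagents that add atoms: hydrogen peroxide, OO (epoxide O)
Why: Peptide-based aspartyl-peracid asymmetric epoxidation; the allylic OH hydrogen-bonds to the peptide so only the proximal 2,3-olefin reacts, and the concerted peracid O-transfer is stereospecific, so the Z-olefin gives the cis-epoxide with the peptide fixing the face and hence both C14 (R) and C15 (S).

**Step 2**
Reactants: 2, cis-epoxy alcohol
Product: 3, [(2R,3S)-3-[(3E)-4,8-dimethylnona-3,7-dien-1-yl]-3-methyloxiran-2-yl]methyl trifluoromethanesulfonate
Conditions: Tf2O (1.1 equiv), 2,6-lutidine (1.5 equiv), CH2Cl2, –78 °C; cold work-up, used at once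
Reagents that add atoms: triflic anhydride, O=S(=O)(OS(=O)(=O)C(F)(F)F)C(F)(F)F
Why: O-sulfonylation of the primary alcohol at low temperature with a hindered base leaves the epoxide and both stereocentres untouched.

**Step 3**
Reactants: 4, (2E,6E)-farnesyl bromide
Product: 5, (2E,6E)-farnesyl phenyl sulfone
Conditions: PhSO2Na (1.5 equiv), DMF, 0 °C → rt
Reagents that add atoms: sodium benzenesulfinate, [Na+].[O-]S(=O)c1ccccc1
Why: SN2 S-alkylation of sulfinate by a primary allylic bromide, with olefin geometry retained.

**Step 4**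
Reactants: 5, farnesyl phenyl sulfone
Product: 6, (2E,6E,10E)-2,6,10-trimethyl-12-(phenylsulfonyl)dodeca-2,6,10-trien-1-ol
Conditions: SeO2 (0.3 equiv), t-BuOOH (3 equiv), salicylic acid (cat.), CH2Cl2, 0 °C → rt; then NaBH4, MeOH, 0 °C (returns over-oxidised enal to the alcohol)
Reagents that add atoms: SeO2, O=[Se]=O, with tert-butyl hydroperoxide, CC(C)(C)OO, as terminal oxidant (one O)
Why: SeO2/TBHP allylic oxidation (ene/[2,3]) is selective for the E-methyl of the terminal isopropylidene; the sulfone-deactivated 2,3-olefin and the internal olefin are left alone.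

**Step 5**
Reactants: 6, 12-hydroxy sulfone
Product: 7, (2E,6E,10E)-12-(phenylthio)farnesyl phenyl sulfone (C1–SO2Ph, C12–SPh)
Conditions: PhSSPh (1.5 equiv), n-Bu3P (1.5 equiv), THF, 0 °C → rt
Reagents that add atoms: diphenyl disulfide, c1ccc(SSc2ccccc2)cc1
Why: Hata-type deoxythiolation (alkoxyphosphonium displaced by thiolate) at a primary allylic carbon proceeds by SN2 without allylic transposition; the sulfone is inert.

**Step 6**
Reactants: 7, sulfone/sulfide; 3, epoxy triflate
Product: 8, (2S,5E)-6,10-dimethyl-2-[(1S,3E,7E,11E)-4,8,12-trimethyl-2-(phenylsulfonyl)-13-(phenylthio)cyclotetradeca-3,7,11-trien-1-yl]undeca-5,9-dien-2-ol (epimer mixture at the two sulfur-bearing carbons)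
Conditions: 7, n-BuLi (2.05 equiv), DABCO (2.1 equiv), THF, –78 → –30 °C, 1 h; –90 °C, add 3 (1.0 equiv) over 30 min; then dilute to 2 mM with THF–HMPA (10:1), –78 → 23 °C, 16 h; aq NH4Cl
Reagents that add atoms: none
Why: Proposed new method: a sulfone/sulfide-differentiated dicarbanion [12+2] macro-annulation. The more basic α-thioallyl lithium at C12 (pKa ≈ 26) alkylates the primary triflate first (C12–C13, α-selective, Biellmann-type). The less basic α-sulfonylallyl lithium at C1 (pKa ≈ 22) remains; it cannot deprotonate C12–H, so 3-exo cyclopropanation is avoided, and on dilution with HMPA and warming it opens the epoxide intramolecularly at the secondary carbon C14 rather than quaternary C15. This closes the 14-membered ring with clean SN2 inversion at C14 and leaves C15–O untouched (C14 is labelled S in 8 only because of the sulfonyl neighbour; it is the R centre of 9). Closest known reactions: dianion alkylation at the more basic site, and the allyl-sulfide-anion/epoxide macrocyclisation used for 14-membered cembranoid alcohols.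

**Step 7**
Reactants: 8, macrocyclic sulfone/sulfide
Product: 9, colleterpenol, (2S,5E)-6,10-dimethyl-2-[(1R,3E,7E,11E)-4,8,12-trimethylcyclotetradeca-3,7,11-trien-1-yl]undeca-5,9-dien-2-ol
Conditions: Li (excess), EtNH2–THF, –78 °C, 30 min; isoprene then NH4Cl quench
Reagents that add atoms: none
Why: Dissolving-metal reductive cleavage of the allylic C–SO2Ph and allylic C–SPh bonds (as in Biellmann/Julia polyprenoid couplings) replaces both by H; the tertiary alkoxide, the isolated trisubstituted olefins and C14/C15 are not affected.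

## Compound list

1 | (2Z,6E)-farnesol | OC/C=C(/C)CC/C=C(\C)CCC=C(C)C | starting material
2 | [(2R,3S)-3-[(3E)-4,8-dimethylnona-3,7-dien-1-yl]-3-methyloxiran-2-yl]methanol | OC[C@H]1O[C@@]1(C)CC/C=C(\C)CCC=C(C)C | intermediate
3 | triflate of 2 | O=S(=O)(OC[C@H]1O[C@@]1(C)CC/C=C(\C)CCC=C(C)C)C(F)(F)F | intermediate
4 | (2E,6E)-farnesyl bromide | BrC/C=C(\C)CC/C=C(\C)CCC=C(C)C | starting material
5 | (2E,6E)-farnesyl phenyl sulfone | O=S(=O)(C/C=C(\C)CC/C=C(\C)CCC=C(C)C)c1ccccc1 | intermediate
6 | (2E,6E,10E)-2,6,10-trimethyl-12-(phenylsulfonyl)dodeca-2,6,10-trien-1-ol | O=S(=O)(C/C=C(\C)CC/C=C(\C)CC/C=C(\C)CO)c1ccccc1 | intermediate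
7 | (2E,6E,10E)-12-(phenylthio)farnesyl phenyl sulfone | O=S(=O)(C/C=C(\C)CC/C=C(\C)CC/C=C(\C)CSc1ccccc1)c1ccccc1 | intermediate
8 | macrocyclic hydroxy sulfone/sulfide (see Step 6) | CC(C)=CCC/C(C)=C/CC[C@](C)(O)[C@H]1C(S(=O)(=O)c2ccccc2)/C=C(\C)CC/C=C(\C)CC/C=C(\C)C(Sc2ccccc2)C1 | intermediate
9 | colleterpenol | CC(C)=CCC/C(C)=C/CC[C@](C)(O)[C@H]1C/C=C(\C)CC/C=C(\C)CC/C=C(\C)CC1 | target

## Summary

Total steps: 7. Longest linear sequence: 5 (4 → 5 → 6 → 7 → 8 → 9).

Steps most likely to fail:

1. **Step 6 (proposed new macro-annulation).** Risks: imperfect C12-versus-C1 chemoselectivity in the triflate alkylation, and a sluggish sulfonyl-anion/epoxide 14-ring closure. Fallback with known chemistry, stepwise: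
   - alkylate the lithiated allyl sulfide of 12-(phenylthio)farnesyl THP ether with 3 (Biellmann alkylation);
   - remove THP and convert C1–OH to C1–SPh (PhSSPh/Bu3P);
   - close the ring by the established allyl-sulfide-anion/epoxide macrocyclisation (n-BuLi, DABCO, THF, –78 °C);
   - desulfurise as in Step 7.
2. **Step 1.** The peptide epoxidation is established for E-allylic alcohols; enantioselectivity on the Z-isomer is untested. Fallback: Sharpless–Katsuki epoxidation of 1 (Ti(OiPr)4, D-(–)-DET, TBHP, 4 Å MS, –20 °C), which gives the same (2R,3S)-epoxide.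
3. **Step 7.** Li/EtNH2 can give some olefin transposition or E/Z leakage at C2=C3 and C10=C11. Fallback: oxidise the C12 sulfide chemoselectively to the sulfone (Mo(VI)/H2O2), then remove both allylic sulfones by Pd-catalysed hydride substitution (PdCl2(dppp), LiBHEt3), which delivers hydride regioselectively.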